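C-numbering used throughout: cyclopentanone C1 (C=O), C2, C3, C4 (quaternary, CH3), C5 (CH bearing the cyclopropane); C9′ is the benzylic CH. The enabling feature is C4: a quaternary ring carbon carrying a methyl group and bonded to ring carbons C3 and C5, i.e. the former carbonyl carbon of a methyl ketone onto which a three-carbon ring (C5, C2, C3) was spiro-fused and then enlarged to four and five members.
Retrosynthetic cuts, in order: two aryl–CHO and three O–CH3 bonds; the C1 oxygen (hydroboration of a C1=C5 alkene); C5–cyclopropyl (cross-coupling); C1 itself (one-carbon insertion between C5 and C2); C3–C4 (1,2-shift in an oxaspiropentane); C4–C5 and C4–CH3 (ylide and Grignard additions); C9′–CH2 (enolate alkylation).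
Forward: acyclic α-aryl methyl ketone → oxaspiropentane → cyclobutanone → cyclopentanone; the cis gem-dimethylcyclopropane is made separately from 3,3-dimethylcyclopropene and joined at C5; C1 is then oxygenated and the arene formylated and demethylated.
Stereochemistry: C9′ from an oxazolidinone-directed alkylation; C4 from Felkin–Anh ylide addition under control of C9′, relayed by the invertive shift; cyclopropane cis by syn-carbometalation with absolute sense from a chiral copper catalyst; C5 by equilibration next to the C1 ketone.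
Key step: step 8

Assumption: the sense of induction of the CuI/diphosphine catalyst on the symmetric cyclopropene (step 13) is taken as drawn; if it is the opposite, the mirror-image ligand is used.
Remark: alcohols 32, 33 and 35 (and 31, 34) are drawn as the diastereomer expected from borane attack on the face of the C4 methyl group; C1 and C5 are corrected in step 17, so their configuration before that is of no consequence. The CIP descriptor of C9′ switches between R and S along the route through priority changes only.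

Step 1
Reactants: 1 (2,4,6-trimethoxyphenyl)acetic acid; 2 (4R)-4-benzyl-1,3-oxazolidin-2-one
Product: 4 (4R)-4-benzyl-3-[2-(2,4,6-trimethoxyphenyl)acetyl]-1,3-oxazolidin-2-one, via mixed pivalic anhydride 3 (not isolated)
Conditions: PivCl, Et3N, THF, −20 °C; then 2, LiCl, −20 → 23 °C
Reagents that add atoms: (4R)-4-benzyl-1,3-oxazolidin-2-one (2), O=C1N[C@H](Cc2ccccc2)CO1
Why: LiCl-assisted N-acylation of the oxazolidinone by a mixed pivalic anhydride is the standard entry to N-acyl oxazolidinones and creates no stereocentre.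

Step 2
Reactants: 4 (4R)-4-benzyl-3-[2-(2,4,6-trimethoxyphenyl)acetyl]-1,3-oxazolidin-2-one; 5 3-bromo-2-methylprop-1-ene
Product: 7 (4R)-4-benzyl-3-[(2R)-4-methyl-2-(2,4,6-trimethoxyphenyl)pent-4-enoyl]-1,3-oxazolidin-2-one, via sodium enolate 6 (not isolated)
Conditions: NaHMDS (1.1 equiv), THF, −78 °C; then 5, −78 → −40 °C
Reagents that add atoms: 3-bromo-2-methylprop-1-ene (5), CC(=C)CBr
Why: Evans alkylation, in which the chelated sodium (Z)-enolate is attacked by the allylic bromide on the face away from the benzyl group of the (R)-auxiliary, setting the future C9′ as (2R) in 7.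

Step 3
Reactants: 7 (4R)-4-benzyl-3-[(2R)-4-methyl-2-(2,4,6-trimethoxyphenyl)pent-4-enoyl]-1,3-oxazolidin-2-one
Product: 8 (4R)-4-benzyl-3-[(2R)-4-methyl-2-(2,4,6-trimethoxyphenyl)pentanoyl]-1,3-oxazolidin-2-one
Conditions: H2 (1 atm), Pd/C, EtOAc, 23 °C
Reagents that add atoms: none
Why: Heterogeneous hydrogenation of the 1,1-disubstituted alkene is selective, leaves the C-benzyl group and the arene alone and does not touch the stereocentre.

Step 4
Reactants: 8 (4R)-4-benzyl-3-[(2R)-4-methyl-2-(2,4,6-trimethoxyphenyl)pentanoyl]-1,3-oxazolidin-2-one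
Product: 10 (2R)-4-methyl-2-(2,4,6-trimethoxyphenyl)pentanoic acid, via lithium peroxycarboxylate 9 (not isolated)
Conditions: LiOH, H2O2, THF/H2O, 0 °C; then Na2SO3; 1 M HCl
Reagents that add atoms: hydrogen peroxide, OO
Why: Hydroperoxide cleavage of the imide attacks the exocyclic carbonyl even of hindered acyl oxazolidinones and is too weakly basic to enolise the α-aryl centre, the peracid salt being reduced by sulfite.

Step 5
Reactants: 10 (2R)-4-methyl-2-(2,4,6-trimethoxyphenyl)pentanoic acid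
Product: 12 (2R)-N-methoxy-N,4-dimethyl-2-(2,4,6-trimethoxyphenyl)pentanamide, via benzotriazolyl ester 11 (not isolated)
Conditions: MeNHOMe·HCl, EDC·HCl, HOBt, N-methylmorpholine, CH2Cl2, 0 → 23 °C
Reagents that add atoms: N,O-dimethylhydroxylamine hydrochloride, CNOC.Cl
Why: Carbodiimide/HOBt amide coupling through the active ester gives the Weinreb amide under conditions that normally preserve α-stereocentres of 2-arylalkanoic acids.

Step 6
Reactants: 12 (2R)-N-methoxy-N,4-dimethyl-2-(2,4,6-trimethoxyphenyl)pentanamide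
Product: 13 (3R)-5-methyl-3-(2,4,6-trimethoxyphenyl)hexan-2-one
Conditions: MeMgBr, THF, 0 °C; 1 M HCl quench
Reagents that add atoms: methylmagnesium bromide, C[Mg]Br
Why: Weinreb ketone synthesis, in which the chelated magnesium adduct stops at single addition and releases the methyl ketone only on quench, the small Grignard reagent adding faster than it deprotonates C9′.

Step 7
Reactants: 13 (3R)-5-methyl-3-(2,4,6-trimethoxyphenyl)hexan-2-one; 14 cyclopropyldiphenylsulfonium tetrafluoroborate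
Product: 16 (2S)-2-methyl-2-[(1R)-3-methyl-1-(2,4,6-trimethoxyphenyl)butyl]-1-oxaspiro[2.2]pentane, via sulfonium alkoxide betaine 15 (not isolated)
Conditions: 14 (1.3 equiv), KHMDS (1.2 equiv), DME, −45 °C; then 13, −45 → −20 °C; NaHCO3 work-up, base-washed silica
Reagents that add atoms: cyclopropyldiphenylsulfonium tetrafluoroborate (14), F[B-](F)(F)F.c1ccc(cc1)[S+](C1CC1)c1ccccc1
Why: Corey–Chaykovsky-type spiro-epoxidation in which the preformed cyclopropylide adds to the carbonyl along the Felkin–Anh trajectory anti to the aryl group on C9′ and the betaine closes with loss of Ph2S, setting C4 as (2S), while the slight deficit of base at low temperature protects C9′ from enolisation.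

Step 8
Reactants: 16 (2S)-2-methyl-2-[(1R)-3-methyl-1-(2,4,6-trimethoxyphenyl)butyl]-1-oxaspiro[2.2]pentane
Product: 17 (2R)-2-methyl-2-[(1R)-3-methyl-1-(2,4,6-trimethoxyphenyl)butyl]cyclobutan-1-one
Conditions: LiBF4 (20 mol %), benzene, 25 → 50 °C
Reagents that add atoms: none
Why: Li+ binds the epoxide oxygen and weakens the C4–O bond; as charge builds at tertiary C4, one cyclopropane CH2 on the spiro carbon C5 shifts to C4 on the side away from the departing oxygen while the oxygen lone pair turns C5 into the carbonyl carbon. The closest known reaction type is the Lewis-acid-promoted oxaspiropentane-to-cyclobutanone (semipinacol, cyclopropylcarbinyl-to-cyclobutyl) rearrangement. The four-membered ring (C5, C2, C3, C4) is closed not by cyclisation of a chain but by a 1,2-alkyl shift that enlarges the three-membered carbocycle by one atom, the new bond being C3–C4, and it is driven by release of the strain of two spiro-fused three-membered rings. The quaternary stereocentre C4 is controlled by the epoxide configuration, because the shift is invertive at C4, and that configuration was fixed by C9′ in step 7. The step needs ring enlargement to outrun a hydride or aryl shift from C9′ and to avoid a long-lived free cation; this is secured by the built-in near-anti alignment of both cyclopropane C–C bonds with the C4–O bond, by the oxygen push that keeps the shift concerted, by the mild non-protic Li+ in a non-polar solvent and by the twisted 2,6-dimethoxyaryl group, which bridges poorly.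

Step 9
Reactants: 17 (2R)-2-methyl-2-[(1R)-3-methyl-1-(2,4,6-trimethoxyphenyl)butyl]cyclobutan-1-one
Product: 19 (2R)-2-methyl-2-[(1R)-3-methyl-1-(2,4,6-trimethoxyphenyl)butyl]cyclopentan-1-one, via β-ketosilane 18 (not isolated)
Conditions: TMSCHN2, Sc(OTf)3 (5 mol %), toluene, 0 → 23 °C; then 1 M HCl, THF, 23 °C
Reagents that add atoms: trimethylsilyldiazomethane, C[Si](C)(C)C=[N+]=[N-]
Why: Lewis-acid-catalysed diazoalkane homologation (Tiffeneau–Demjanov-type ring expansion) in which the unsubstituted CH2 (C2) migrates in preference to quaternary C4, so that the new carbon C1 lands between C5 and C2, C4 is untouched and protodesilylation frees the ketone.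

Step 10
Reactants: 19 (2R)-2-methyl-2-[(1R)-3-methyl-1-(2,4,6-trimethoxyphenyl)butyl]cyclopentan-1-one
Product: 21 (5R)-5-methyl-5-[(1S)-3-methyl-1-(2,4,6-trimethoxyphenyl)butyl]cyclopent-1-en-1-yl trifluoromethanesulfonate, via potassium enolate 20 (not isolated)
Conditions: KHMDS, THF, −78 °C; then PhNTf2, −78 → 0 °C
Reagents that add atoms: N-phenylbis(trifluoromethanesulfonimide), FC(F)(F)S(=O)(=O)N(c1ccccc1)S(=O)(=O)C(F)(F)F
Why: Enolisation can only occur toward C1 because C4 is quaternary, and O-sulfonylation of the enolate with PhNTf2 is the standard enol triflate synthesis.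

Step 11
Reactants: 22 3-methylbut-2-enal
Product: 23 4-methyl-N′-[(E)-3-methylbut-2-enylidene]benzenesulfonohydrazide
Conditions: TsNHNH2, MeOH, 23 °C
Reagents that add atoms: 4-methylbenzenesulfonohydrazide, Cc1ccc(cc1)S(=O)(=O)NN
Why: Condensation of an aldehyde with a sulfonyl hydrazide gives the crystalline tosylhydrazone.

Step 12
Reactants: 23 4-methyl-N′-[(E)-3-methylbut-2-enylidene]benzenesulfonohydrazide
Product: 25 3,3-dimethylcyclopropene, via vinyldiazoalkane 24 (not isolated)
Conditions: NaOMe, diglyme, 140 °C, product swept with N2 into a −78 °C trap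
Reagents that add atoms: none
Why: Bamford–Stevens reaction in which the sodium salt loses sulfinate to the vinyl diazoalkane and then N2 to a vinylcarbene that closes to the cyclopropene, a known route to 3,3-dialkylcyclopropenes that creates no stereocentre.

Step 13
Reactants: 21 (5R)-5-methyl-5-[(1S)-3-methyl-1-(2,4,6-trimethoxyphenyl)butyl]cyclopent-1-en-1-yl trifluoromethanesulfonate; 25 3,3-dimethylcyclopropene; 26 2-(2-bromoethyl)-2-methyl-1,3-dioxolane
Product: 30 2-[2-[(1R,3S)-2,2-dimethyl-3-[(5R)-5-methyl-5-[(1S)-3-methyl-1-(2,4,6-trimethoxyphenyl)butyl]cyclopent-1-en-1-yl]cyclopropyl]ethyl]-2-methyl-1,3-dioxolane, via Grignard reagent 27 (not isolated), via cyclopropylmagnesium bromide 28 (not isolated), via cyclopropylzinc chloride 29 (not isolated)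
Conditions: 26 (1.5 equiv), Mg, THF, 30 °C; added slowly to 25 (2 equiv), CuI (5 mol %), (R,S)-Josiphos [(R)-1-[(S)-2-(diphenylphosphino)ferrocenyl]ethyldicyclohexylphosphine, 5.5 mol %], toluene, −40 → −10 °C; excess 25 purged; ZnCl2, THF, 0 °C; then 21 (1 equiv), Pd(OAc)2 (5 mol %), SPhos (10 mol %), THF, 50 °C
Reagents that add atoms: 3,3-dimethylcyclopropene (25), CC1(C)C=C1; 2-(2-bromoethyl)-2-methyl-1,3-dioxolane (26), CC1(CCBr)OCCO1
Why: Copper-catalysed asymmetric carbomagnesiation of the strained cyclopropene is a syn addition, so magnesium ends up cis to the new side chain and the chiral diphosphine decides which of the two enantiotopic faces of an alkene carbon is alkylated, and the Mg → Zn → Pd transmetalations and the reductive elimination of the Negishi coupling all retain configuration at the cyclopropyl carbon, so that 30 carries the cis-cyclopropane of the target while any minor enantiomer of 28 ends up as a separable diastereomer.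

Step 14
Reactants: 30 2-[2-[(1R,3S)-2,2-dimethyl-3-[(5R)-5-methyl-5-[(1S)-3-methyl-1-(2,4,6-trimethoxyphenyl)butyl]cyclopent-1-en-1-yl]cyclopropyl]ethyl]-2-methyl-1,3-dioxolane
Product: 32 (1S,2S,3R)-2-[(1R,3R)-2,2-dimethyl-3-[2-(2-methyl-1,3-dioxolan-2-yl)ethyl]cyclopropyl]-3-methyl-3-[(1S)-3-methyl-1-(2,4,6-trimethoxyphenyl)butyl]cyclopentan-1-ol, via alkylborane 31 (not isolated)
Conditions: BH3·THF, THF, 0 → 23 °C; then NaOH, H2O2, 0 → 23 °C
Reagents that add atoms: hydrogen peroxide, OO
Why: Brown hydroboration–oxidation places boron on the less substituted C1 and hydrogen on C5 in a syn addition expected from the face of the C4 methyl group, and oxidation of the C–B bond with retention gives the C1 alcohol.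

Step 15
Reactants: 32 (1S,2S,3R)-2-[(1R,3R)-2,2-dimethyl-3-[2-(2-methyl-1,3-dioxolan-2-yl)ethyl]cyclopropyl]-3-methyl-3-[(1S)-3-methyl-1-(2,4,6-trimethoxyphenyl)butyl]cyclopentan-1-ol
Product: 33 (1S,2S,3R)-3-[(1S)-1-(3,5-dibromo-2,4,6-trimethoxyphenyl)-3-methylbutyl]-2-[(1R,3R)-2,2-dimethyl-3-[2-(2-methyl-1,3-dioxolan-2-yl)ethyl]cyclopropyl]-3-methylcyclopentan-1-ol
Conditions: NBS (2.1 equiv), MeCN, 0 °C, dark
Reagents that add atoms: N-bromosuccinimide, BrN1C(=O)CCC1=O
Why: Electrophilic aromatic bromination takes the only two free ring positions, each flanked by two methoxy groups and far more nucleophilic than any other site, under conditions that generate no strong acid.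

Step 16
Reactants: 33 (1S,2S,3R)-3-[(1S)-1-(3,5-dibromo-2,4,6-trimethoxyphenyl)-3-methylbutyl]-2-[(1R,3R)-2,2-dimethyl-3-[2-(2-methyl-1,3-dioxolan-2-yl)ethyl]cyclopropyl]-3-methylcyclopentan-1-ol
Product: 35 (1S,2S,3R)-3-[(1S)-1-(3,5-diformyl-2,4,6-trimethoxyphenyl)-3-methylbutyl]-2-[(1R,3R)-2,2-dimethyl-3-[2-(2-methyl-1,3-dioxolan-2-yl)ethyl]cyclopropyl]-3-methylcyclopentan-1-ol, via trilithiated intermediate 34 (not isolated)
Conditions: t-BuLi (5.5 equiv), THF, −78 °C; then DMF, −78 → 0 °C; H2O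
Reagents that add atoms: N,N-dimethylformamide, CN(C)C=O
Why: Bromine–lithium exchange followed by Bouveault-type formylation works because the first equivalent of t-BuLi only forms the alkoxide, each aryllithium is stabilised by two flanking methoxy groups and the DMF adducts release the aldehydes only on aqueous quench, all without acid that could open the cyclopropane or the ketal.

Step 17
Reactants: 35 (1S,2S,3R)-3-[(1S)-1-(3,5-diformyl-2,4,6-trimethoxyphenyl)-3-methylbutyl]-2-[(1R,3R)-2,2-dimethyl-3-[2-(2-methyl-1,3-dioxolan-2-yl)ethyl]cyclopropyl]-3-methylcyclopentan-1-ol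
Product: 37 (2R,3R)-3-[(1S)-1-(3,5-diformyl-2,4,6-trimethoxyphenyl)-3-methylbutyl]-2-[(1R,3R)-2,2-dimethyl-3-[2-(2-methyl-1,3-dioxolan-2-yl)ethyl]cyclopropyl]-3-methylcyclopentan-1-one, via C5-epimeric ketone 36 (not isolated)
Conditions: Dess–Martin periodinane, CH2Cl2, 23 °C; aqueous work-up; then DBU (0.3 equiv), toluene (dilute), 23 → 40 °C
Reagents that add atoms: none
Why: Dess–Martin oxidation gives the C1 ketone, and amidine-catalysed enolisation then equilibrates C5 to the more stable epimer with the cyclopropyl group trans to the bulky C4 side chain, which is the target configuration (thermodynamic control), the hindered, non-enolisable aryl aldehydes being poor aldol acceptors.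

Step 18
Reactants: 37 (2R,3R)-3-[(1S)-1-(3,5-diformyl-2,4,6-trimethoxyphenyl)-3-methylbutyl]-2-[(1R,3R)-2,2-dimethyl-3-[2-(2-methyl-1,3-dioxolan-2-yl)ethyl]cyclopropyl]-3-methylcyclopentan-1-one
Product: 39 macrocarpal N, via triphenol ketal 38 (not isolated)
Conditions: 4-MeC6H4SLi (from 4-MeC6H4SH, n-BuLi; 8 equiv), HMPA/toluene, 110 °C; then 1 M HCl, THF, 23 °C
Reagents that add atoms: water, O
Why: Thiolate SN2 demethylation of aryl methyl ethers activated by ortho and para formyl groups proceeds without acid and so spares the gem-dimethylcyclopropane, and the mild aqueous acid then hydrolyses the dioxolane to the side-chain ketone without touching any stereocentre.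

Compound list
1 | (2,4,6-trimethoxyphenyl)acetic acid | COc1cc(OC)c(CC(=O)O)c(OC)c1 | starting material
2 | (4R)-4-benzyl-1,3-oxazolidin-2-one | O=C1N[C@H](Cc2ccccc2)CO1 | starting material
3 | 2-(2,4,6-trimethoxyphenyl)acetic pivalic anhydride | COc1cc(OC)c(CC(=O)OC(=O)C(C)(C)C)c(OC)c1 | intermediate
4 | (4R)-4-benzyl-3-[2-(2,4,6-trimethoxyphenyl)acetyl]-1,3-oxazolidin-2-one | COc1cc(OC)c(CC(=O)N2[C@H](Cc3ccccc3)COC2=O)c(OC)c1 | intermediate
5 | 3-bromo-2-methylprop-1-ene | CC(=C)CBr | starting material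
6 | sodium (Z)-enolate of 4 | [Na+].[O-]/C(=C\c1c(OC)cc(OC)cc1OC)N1[C@H](Cc2ccccc2)COC1=O | intermediate
7 | (4R)-4-benzyl-3-[(2R)-4-methyl-2-(2,4,6-trimethoxyphenyl)pent-4-enoyl]-1,3-oxazolidin-2-one | O=C([C@H](CC(C)=C)c1c(OC)cc(OC)cc1OC)N1[C@H](Cc2ccccc2)COC1=O | intermediate
8 | (4R)-4-benzyl-3-[(2R)-4-methyl-2-(2,4,6-trimethoxyphenyl)pentanoyl]-1,3-oxazolidin-2-one | O=C([C@H](CC(C)C)c1c(OC)cc(OC)cc1OC)N1[C@H](Cc2ccccc2)COC1=O | intermediate
9 | lithium (2R)-4-methyl-2-(2,4,6-trimethoxyphenyl)pentaneperoxoate | [Li+].[O-]OC(=O)[C@H](CC(C)C)c1c(OC)cc(OC)cc1OC | intermediate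
10 | (2R)-4-methyl-2-(2,4,6-trimethoxyphenyl)pentanoic acid | OC(=O)[C@H](CC(C)C)c1c(OC)cc(OC)cc1OC | intermediate
11 | 1H-benzotriazol-1-yl (2R)-4-methyl-2-(2,4,6-trimethoxyphenyl)pentanoate | O=C(On1nnc2ccccc12)[C@H](CC(C)C)c1c(OC)cc(OC)cc1OC | intermediate
12 | (2R)-N-methoxy-N,4-dimethyl-2-(2,4,6-trimethoxyphenyl)pentanamide | CON(C)C(=O)[C@H](CC(C)C)c1c(OC)cc(OC)cc1OC | intermediate
13 | (3R)-5-methyl-3-(2,4,6-trimethoxyphenyl)hexan-2-one | CC(=O)[C@H](CC(C)C)c1c(OC)cc(OC)cc1OC | intermediate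
14 | cyclopropyldiphenylsulfonium tetrafluoroborate | F[B-](F)(F)F.c1ccc(cc1)[S+](C1CC1)c1ccccc1 | starting material
15 | (2S,3R)-2-[1-(diphenylsulfonio)cyclopropyl]-5-methyl-3-(2,4,6-trimethoxyphenyl)hexan-2-olate | [O-][C@](C)(C1(CC1)[S+](c1ccccc1)c1ccccc1)[C@H](CC(C)C)c1c(OC)cc(OC)cc1OC | intermediate
16 | (2S)-2-methyl-2-[(1R)-3-methyl-1-(2,4,6-trimethoxyphenyl)butyl]-1-oxaspiro[2.2]pentane | C[C@]1(OC12CC2)[C@H](CC(C)C)c1c(OC)cc(OC)cc1OC | intermediate
17 | (2R)-2-methyl-2-[(1R)-3-methyl-1-(2,4,6-trimethoxyphenyl)butyl]cyclobutan-1-one | O=C1CC[C@]1(C)[C@H](CC(C)C)c1c(OC)cc(OC)cc1OC | intermediate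
18 | (2R)-2-methyl-2-[(1R)-3-methyl-1-(2,4,6-trimethoxyphenyl)butyl]-5-(trimethylsilyl)cyclopentan-1-one (uncontrolled at the silyl-bearing carbon) | O=C1C([Si](C)(C)C)CC[C@]1(C)[C@H](CC(C)C)c1c(OC)cc(OC)cc1OC | intermediate
19 | (2R)-2-methyl-2-[(1R)-3-methyl-1-(2,4,6-trimethoxyphenyl)butyl]cyclopentan-1-one | O=C1CCC[C@]1(C)[C@H](CC(C)C)c1c(OC)cc(OC)cc1OC | intermediate
20 | potassium enolate of 19 | [K+].[O-]C1=CCC[C@]1(C)[C@H](CC(C)C)c1c(OC)cc(OC)cc1OC | intermediate
21 | (5R)-5-methyl-5-[(1S)-3-methyl-1-(2,4,6-trimethoxyphenyl)butyl]cyclopent-1-en-1-yl trifluoromethanesulfonate | FC(F)(F)S(=O)(=O)OC1=CCC[C@]1(C)[C@H](CC(C)C)c1c(OC)cc(OC)cc1OC | intermediate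
22 | 3-methylbut-2-enal | CC(C)=CC=O | starting material
23 | 4-methyl-N′-[(E)-3-methylbut-2-enylidene]benzenesulfonohydrazide | CC(C)=C/C=N/NS(=O)(=O)c1ccc(C)cc1 | intermediate
24 | 1-diazo-3-methylbut-2-ene | CC(C)=CC=[N+]=[N-] | intermediate
25 | 3,3-dimethylcyclopropene | CC1(C)C=C1 | intermediate
26 | 2-(2-bromoethyl)-2-methyl-1,3-dioxolane | CC1(CCBr)OCCO1 | starting material
27 | [2-(2-methyl-1,3-dioxolan-2-yl)ethyl]magnesium bromide | CC1(CC[Mg]Br)OCCO1 | intermediate
28 | [(1S,3S)-2,2-dimethyl-3-[2-(2-methyl-1,3-dioxolan-2-yl)ethyl]cyclopropyl]magnesium bromide (cis) | CC1(CC[C@@H]2[C@H]([Mg]Br)C2(C)C)OCCO1 | intermediate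
29 | [(1S,3S)-2,2-dimethyl-3-[2-(2-methyl-1,3-dioxolan-2-yl)ethyl]cyclopropyl]zinc chloride (cis) | CC1(CC[C@@H]2[C@H]([Zn]Cl)C2(C)C)OCCO1 | intermediate
30 | 2-[2-[(1R,3S)-2,2-dimethyl-3-[(5R)-5-methyl-5-[(1S)-3-methyl-1-(2,4,6-trimethoxyphenyl)butyl]cyclopent-1-en-1-yl]cyclopropyl]ethyl]-2-methyl-1,3-dioxolane (cis-cyclopropane) | CC1(CC[C@@H]2[C@H](C3=CCC[C@]3(C)[C@H](CC(C)C)c3c(OC)cc(OC)cc3OC)C2(C)C)OCCO1 | intermediate
31 | C1 monoalkylborane from 30 (boron in place of the hydroxyl group of 32) | B[C@H]1CC[C@](C)([C@H](CC(C)C)c2c(OC)cc(OC)cc2OC)[C@@H]1[C@H]1[C@@H](CCC2(C)OCCO2)C1(C)C | intermediate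
32 | (1S,2S,3R)-2-[(1R,3R)-2,2-dimethyl-3-[2-(2-methyl-1,3-dioxolan-2-yl)ethyl]cyclopropyl]-3-methyl-3-[(1S)-3-methyl-1-(2,4,6-trimethoxyphenyl)butyl]cyclopentan-1-ol | O[C@H]1CC[C@](C)([C@H](CC(C)C)c2c(OC)cc(OC)cc2OC)[C@@H]1[C@H]1[C@@H](CCC2(C)OCCO2)C1(C)C | intermediate
33 | (1S,2S,3R)-3-[(1S)-1-(3,5-dibromo-2,4,6-trimethoxyphenyl)-3-methylbutyl]-2-[(1R,3R)-2,2-dimethyl-3-[2-(2-methyl-1,3-dioxolan-2-yl)ethyl]cyclopropyl]-3-methylcyclopentan-1-ol | O[C@H]1CC[C@](C)([C@H](CC(C)C)c2c(OC)c(Br)c(OC)c(Br)c2OC)[C@@H]1[C@H]1[C@@H](CCC2(C)OCCO2)C1(C)C | intermediate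
34 | lithium alkoxide of 33 with both bromine atoms exchanged for lithium | [Li]O[C@H]1CC[C@](C)([C@H](CC(C)C)c2c(OC)c([Li])c(OC)c([Li])c2OC)[C@@H]1[C@H]1[C@@H](CCC2(C)OCCO2)C1(C)C | intermediate
35 | (1S,2S,3R)-3-[(1S)-1-(3,5-diformyl-2,4,6-trimethoxyphenyl)-3-methylbutyl]-2-[(1R,3R)-2,2-dimethyl-3-[2-(2-methyl-1,3-dioxolan-2-yl)ethyl]cyclopropyl]-3-methylcyclopentan-1-ol | O[C@H]1CC[C@](C)([C@H](CC(C)C)c2c(OC)c(C=O)c(OC)c(C=O)c2OC)[C@@H]1[C@H]1[C@@H](CCC2(C)OCCO2)C1(C)C | intermediate
36 | (2S,3R)-3-[(1S)-1-(3,5-diformyl-2,4,6-trimethoxyphenyl)-3-methylbutyl]-2-[(1R,3R)-2,2-dimethyl-3-[2-(2-methyl-1,3-dioxolan-2-yl)ethyl]cyclopropyl]-3-methylcyclopentan-1-one (C5 epimer of 37) | O=C1CC[C@](C)([C@H](CC(C)C)c2c(OC)c(C=O)c(OC)c(C=O)c2OC)[C@@H]1[C@H]1[C@@H](CCC2(C)OCCO2)C1(C)C | intermediate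
37 | (2R,3R)-3-[(1S)-1-(3,5-diformyl-2,4,6-trimethoxyphenyl)-3-methylbutyl]-2-[(1R,3R)-2,2-dimethyl-3-[2-(2-methyl-1,3-dioxolan-2-yl)ethyl]cyclopropyl]-3-methylcyclopentan-1-one | O=C1CC[C@](C)([C@H](CC(C)C)c2c(OC)c(C=O)c(OC)c(C=O)c2OC)[C@H]1[C@H]1[C@@H](CCC2(C)OCCO2)C1(C)C | intermediate
38 | (2R,3R)-3-[(1S)-1-(3,5-diformyl-2,4,6-trihydroxyphenyl)-3-methylbutyl]-2-[(1R,3R)-2,2-dimethyl-3-[2-(2-methyl-1,3-dioxolan-2-yl)ethyl]cyclopropyl]-3-methylcyclopentan-1-one | O=C1CC[C@](C)([C@H](CC(C)C)c2c(O)c(C=O)c(O)c(C=O)c2O)[C@H]1[C@H]1[C@@H](CCC2(C)OCCO2)C1(C)C | intermediate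
39 | macrocarpal N, 5-[(1S)-1-[(1R,2R)-2-[(1R,3R)-2,2-dimethyl-3-(3-oxobutyl)cyclopropyl]-1-methyl-3-oxocyclopentyl]-3-methylbutyl]-2,4,6-trihydroxybenzene-1,3-dicarbaldehyde | CC(=O)CC[C@@H]1[C@H]([C@H]2C(=O)CC[C@]2(C)[C@H](CC(C)C)c2c(O)c(C=O)c(O)c(C=O)c2O)C1(C)C | target

Total step count: 18. Longest linear sequence: 16 steps (steps 1–10, then 13–18); the cyclopropene branch (steps 11–12) joins at step 13.

Steps most likely to fail

Step 8. As the C4–O bond ionises, a 1,2-shift of hydride or of the electron-rich aryl group from C9′ may compete with ring enlargement, or a free cyclopropylcarbinyl cation may live long enough to erode the transfer of configuration to C4. The fallback sets out from 13 and returns at 17, and deactivates the arene for the rearrangement. NBS (2 equiv, MeCN, 0 °C) would convert 13 into (3R)-3-(3,5-dibromo-2,4,6-trimethoxyphenyl)-5-methylhexan-2-one F1. The ylide addition of step 7 would give (2S)-2-[(1R)-1-(3,5-dibromo-2,4,6-trimethoxyphenyl)-3-methylbutyl]-2-methyl-1-oxaspiro[2.2]pentane F2. LiBF4 would give (2R)-2-[(1R)-1-(3,5-dibromo-2,4,6-trimethoxyphenyl)-3-methylbutyl]-2-methylcyclobutan-1-one F3, the two bromine atoms making both a benzylic cation at C9′ and an aryl bridge much less accessible. Hydrogenolysis of both C–Br bonds (H2, Pd/C, Et3N, EtOAc) would return 17.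

Step 13. The chiral copper catalyst may discriminate poorly between the two enantiotopic faces of each alkene carbon of the symmetric cyclopropene, and the one-pot relay to zinc and palladium may stall at the doubly hindered C5–cyclopropyl bond. The fallback sets out from 21 (with 25 and 26) and returns at 30, replacing catalyst control by separation against the enantiopure partner. Grignard reagent 27 with stoichiometric CuBr·SMe2 would add syn to 25 to give the racemic cis-[2,2-dimethyl-3-[2-(2-methyl-1,3-dioxolan-2-yl)ethyl]cyclopropyl]copper F4. ZnCl2 would give the racemic cis-cyclopropylzinc chloride F5. Negishi coupling with 21 would give 30 together with its diastereomer carrying the mirror-image cyclopropane F6, to be removed by chromatography.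

Step 7. The ylide may add with low facial selectivity, or its basicity may partly enolise 13 and erode C9′. The fallback sets out from 13 and returns at 16. Non-basic titanium-mediated cyclopropylidenation with Cp2Ti(C3H5)2 (toluene, 60 °C) would give 2-[(3S)-2-cyclopropylidene-5-methylhexan-3-yl]-1,3,5-trimethoxybenzene F7. Neutral epoxidation with dimethyldioxirane (acetone, −20 °C) is expected to occur anti to the aryl group in the conformer that has C9′–H eclipsing the C=C bond (allylic 1,3-strain control), which leads to the same diastereomer 16.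

Further compounds
F1 | step 8 | (3R)-3-(3,5-dibromo-2,4,6-trimethoxyphenyl)-5-methylhexan-2-one | CC(=O)[C@H](CC(C)C)c1c(OC)c(Br)c(OC)c(Br)c1OC
F2 | step 8 | (2S)-2-[(1R)-1-(3,5-dibromo-2,4,6-trimethoxyphenyl)-3-methylbutyl]-2-methyl-1-oxaspiro[2.2]pentane | C[C@]1(OC12CC2)[C@H](CC(C)C)c1c(OC)c(Br)c(OC)c(Br)c1OC
F3 | step 8 | (2R)-2-[(1R)-1-(3,5-dibromo-2,4,6-trimethoxyphenyl)-3-methylbutyl]-2-methylcyclobutan-1-one | O=C1CC[C@]1(C)[C@H](CC(C)C)c1c(OC)c(Br)c(OC)c(Br)c1OC
F4 | step 13 | racemic cis-[2,2-dimethyl-3-[2-(2-methyl-1,3-dioxolan-2-yl)ethyl]cyclopropyl]copper | CC1(CC[C@@H]2[C@H]([Cu])C2(C)C)OCCO1.CC1(CC[C@H]2[C@@H]([Cu])C2(C)C)OCCO1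
F5 | step 13 | racemic cis-[2,2-dimethyl-3-[2-(2-methyl-1,3-dioxolan-2-yl)ethyl]cyclopropyl]zinc chloride | CC1(CC[C@@H]2[C@H]([Zn]Cl)C2(C)C)OCCO1.CC1(CC[C@H]2[C@@H]([Zn]Cl)C2(C)C)OCCO1
F6 | step 13 | diastereomer of 30 with the mirror-image cis-cyclopropane | CC1(CC[C@H]2[C@@H](C3=CCC[C@]3(C)[C@H](CC(C)C)c3c(OC)cc(OC)cc3OC)C2(C)C)OCCO1
F7 | step 7 | 2-[(3S)-2-cyclopropylidene-5-methylhexan-3-yl]-1,3,5-trimethoxybenzene | CC(=C1CC1)[C@H](CC(C)C)c1c(OC)cc(OC)cc1OC
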